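**Retrosynthetic overview**
1. Ring A is the phenol ring (C1 OH, C2 Br, C3 H, C4 Br, C5 H, C6 O–ring B). Its brominated carbon C2 lies directly beside the carbinol carbon C1. A C(O)–C(Br)=C unit of this kind is what remains when CBr2 is spliced into an enol ether C=C, so C2 is treated as an inserted carbene carbon.
2. C4–Br is disconnected first and is therefore made last. C4 is para to the OH and both ortho sites are filled, so 2-bromo-6-(2,4-dibromophenoxy)phenol is the penultimate compound.
3. Key cut: C1–C2 and C2–C3 are broken and C1–C3 is rejoined. This contracts ring A to a 2-siloxy-3-aryloxycyclopenta-1,3-diene plus bromoform.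
4. The diene goes back by soft enolisation to 2-(2,4-dibromophenoxy)cyclopent-2-enone, and that to 2,3-epoxycyclopentanone plus 2,4-dibromophenol. The hindered diaryl ether C–O bond is thus made by SN2 at an sp3 carbon.
5. Ring order: ring B and the five-membered carbocycle are bought. The oxirane comes first (transient handle), then the cyclopropane (transient), then six-membered ring A by opening of the cyclopropane.

Key step: step 4

Assumption: ring A atom numbers are those of the target phenol. The target is achiral; compounds 2, 4 and 8 are racemic with transient stereocentres, and one enantiomer is drawn for each.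

**Step 1**
Reactants: 1 cyclopent-2-en-1-one
Product: 2 racemic cis-fused 6-oxabicyclo[3.1.0]hexan-2-one (2,3-epoxycyclopentanone)
Conditions: 30% aq. H2O2, NaOH (cat.), MeOH, 0 °C
Reagents that add atoms: hydrogen peroxide, OO
Why: Weitz–Scheffer nucleophilic epoxidation, in which hydroperoxide adds to C3 of the enone and the enolate closes on oxygen; the two new stereocentres are cis by the ring fusion and racemic, which does not matter because both are erased in step 2.

**Step 2**
Reactants: 2 2,3-epoxycyclopentanone; 3 2,4-dibromophenol
Product: 5 2-(2,4-dibromophenoxy)cyclopent-2-en-1-one, via hydroxy ketone 4 (not isolated)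
Conditions: 2 (1.2 equiv), KH (0.2 equiv), THF–DMPU, 65 °C
Reagents that add atoms: none
Why: This is the known route from α,β-epoxy ketones and phenols to 2-aryloxyenones, in which the phenoxide opens the oxirane by SN2 at the carbonyl-activated α-carbon with inversion (trans-4), E1cB loss of hydroxide removes both stereocentres, and the hydroxide regenerates phenoxide so that the medium stays only as basic as the weakly basic dibromophenoxide until 3 is used up.

**Step 3**
Reactants: 5 2-(2,4-dibromophenoxy)cyclopent-2-en-1-one
Product: 6 tert-butyl{[5-(2,4-dibromophenoxy)cyclopenta-1,4-dien-1-yl]oxy}dimethylsilane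
Conditions: TBSOTf (1.1 equiv), Et3N (1.5 equiv), Et2O, −78 → 0 °C; cold pentane, decant from the ammonium triflate, concentrate at ≤0 °C, use at once
Reagents that add atoms: tert-butyldimethylsilyl trifluoromethanesulfonate, CC(C)(C)[Si](C)(C)OS(=O)(=O)C(F)(F)F
Why: Soft enolisation as known for cyclopentenones, in which O-silylation gives a siloxyallyl cation and Et3N removes the kinetic α′ proton to give the cross-conjugated 2-siloxydiene; the amine is too weak to deprotonate the acidic ring CH2 of the product, whereas a preformed lithium dienolate would do so and move the double bonds.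

**Step 4**
Reactants: 6 tert-butyl{[5-(2,4-dibromophenoxy)cyclopenta-1,4-dien-1-yl]oxy}dimethylsilane; 7 bromoform
Product: 10 2-bromo-6-(2,4-dibromophenoxy)phenol, via dibromocyclopropane 8 (not isolated), via aryl silyl ether 9 (not isolated)
Conditions: 7 (4 equiv), 2,6-di-tert-butyl-4-methylpyridine (1.2 equiv), pentane, −40 °C, KOtBu (1 M in THF, 4.5 equiv) by syringe pump; then AcOH, Bu4NF, THF, 0 °C
Reagents that add atoms: bromoform (compound 7), BrC(Br)Br
Why: Tribromomethanide from 7 loses bromide to give singlet CBr2, which adds in a concerted but asynchronous [2+1] cheletropic step to the siloxy-bearing double bond of 6 (C1=C3 in ring A numbering), making C1–C2 and C2–C3 and closing the three-membered ring of cis-fused 8. The endo bromide of 8 then leaves in concert with disrotatory two-electron electrocyclic cleavage of the shared C1–C3 bond (Woodward–Hoffmann–DePuy rule), pushed by the siloxy oxygen, so six-membered ring A arises by one-carbon ring expansion and not by an end-to-end cyclisation. The cation so formed is the C4-protonated arenium ion of 9, so loss of the C4 proton with silicon kept on oxygen is taken as the main exit, any material that loses silicon instead passes through the cyclohexa-2,5-dienone tautomer to the same phenol, and buffered fluoride brings everything to 10 without an oxidant. The closest known reactions are the dihalocarbene ring expansions of cyclic silyl enol ethers to 2-haloenones, of indanone silyl enol ethers to 2-halo-1-naphthols and of cyclopentadiene or indene to haloarenes. The step needs site selectivity for C1=C3 over C5=C6, secured because positive charge builds on the oxygen-bearing carbon and OSi is a much better donor than an oxygen sharing its lone pair with the electron-poor, ortho-brominated ring B, and it needs positional integrity of the diene, secured by −40 °C (no [1,5]-H shift), by feeding the base slowly into excess 7 so that free tert-butoxide does not linger beside the acidic ring CH2, and by the hindered pyridine that carries released HBr away from the acid-labile enol ether. The two stereocentres of 8 are cis by the geometry of the ring fusion and vanish on aromatisation, and the silyl group left on 9 keeps the product out of Reimer–Tiemann attack by surplus carbene.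

**Step 5**
Reactants: 10 2-bromo-6-(2,4-dibromophenoxy)phenol
Product: 11 2,4-dibromo-6-(2,4-dibromophenoxy)phenol (target)
Conditions: NBS (1.0 equiv), MeCN, 0 °C
Reagents that add atoms: N-bromosuccinimide, O=C1CCC(=O)N1Br
Why: Electrophilic aromatic bromination directed by the free OH, whose ortho positions C2 and C6 are both occupied so that only para C4 is open, while C3 and C5 are meta to the OH and ring B is deactivated by two bromines, so one equivalent should stop at the target.

**Compound list**
1 | cyclopent-2-en-1-one | O=C1C=CCC1 | starting material
2 | racemic cis-fused 6-oxabicyclo[3.1.0]hexan-2-one (one enantiomer drawn) | O=C1CC[C@@H]2O[C@H]12 | intermediate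
3 | 2,4-dibromophenol | Oc1ccc(Br)cc1Br | starting material
4 | racemic trans-2-(2,4-dibromophenoxy)-3-hydroxycyclopentan-1-one (one enantiomer drawn, not isolated) | O=C1CC[C@H](O)[C@H]1Oc1ccc(Br)cc1Br | intermediate
5 | 2-(2,4-dibromophenoxy)cyclopent-2-en-1-one | O=C1CCC=C1Oc1ccc(Br)cc1Br | intermediate
6 | tert-butyl{[5-(2,4-dibromophenoxy)cyclopenta-1,4-dien-1-yl]oxy}dimethylsilane | CC(C)(C)[Si](C)(C)OC1=CCC=C1Oc1ccc(Br)cc1Br | intermediate
7 | bromoform | BrC(Br)Br | starting material
8 | racemic cis-fused tert-butyl{[6,6-dibromo-2-(2,4-dibromophenoxy)bicyclo[3.1.0]hex-2-en-1-yl]oxy}dimethylsilane (one enantiomer drawn, not isolated) | CC(C)(C)[Si](C)(C)O[C@@]12C(Oc3ccc(Br)cc3Br)=CC[C@@H]1C2(Br)Br | intermediate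
9 | tert-butyl[2-bromo-6-(2,4-dibromophenoxy)phenoxy]dimethylsilane (not isolated) | CC(C)(C)[Si](C)(C)Oc1c(Br)cccc1Oc1ccc(Br)cc1Br | intermediate
10 | 2-bromo-6-(2,4-dibromophenoxy)phenol | Oc1c(Br)cccc1Oc1ccc(Br)cc1Br | intermediate
11 | 2,4-dibromo-6-(2,4-dibromophenoxy)phenol | Oc1c(Br)cc(Br)cc1Oc1ccc(Br)cc1Br | target

Total step count: 5
Longest linear sequence: 5 steps (1 → 2 → 5 → 6 → 10 → 11)

**Steps most likely to fail**

**Step 4.**
- What may go wrong: the carbene may add in part to the aryloxy-bearing double bond. The double bonds may migrate through the cyclopentadienide before the carbene arrives. Released acid may protonate the enol ether. The first two processes would put the new C–Br carbon at another position of ring A.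
- Fallback: it removes the competing double bond and the acidic CH2 by running the ring expansion one oxidation level lower. It sets out from 3.
- 3 is alkylated with 2-chlorocyclopentanone (K2CO3, acetone, reflux) to racemic 2-(2,4-dibromophenoxy)cyclopentan-1-one F1.
- Kinetic deprotonation at the unsubstituted α-carbon and silylation (LiN(SiMe3)2, THF, −78 °C, then TBSOTf) gives the silyl enol ether tert-butyl{[5-(2,4-dibromophenoxy)cyclopent-1-en-1-yl]oxy}dimethylsilane F2, which has a single C=C.
- CHBr3 and KOtBu in pentane at −20 °C add the carbene anti to the aryloxy group to give the dibromocyclopropane tert-butyl{[6,6-dibromo-2-(2,4-dibromophenoxy)bicyclo[3.1.0]hexan-1-yl]oxy}dimethylsilane F3.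
- F3 opens in the flask with loss of bromide and silicon to 2-bromo-6-(2,4-dibromophenoxy)cyclohex-2-en-1-one F4.
- Dehydrogenation with DDQ in dioxane at reflux aromatises F4, and the route is rejoined at 10.

**Step 3.**
- What may go wrong: the double bonds may drift, the diene may dimerise by Diels–Alder reaction, or the enol ether may hydrolyse while it is freed from the ammonium salt and concentrated.
- Fallback: it gives up the five-membered ring and takes ring A from an arene. It sets out from 3.
- SNAr of 3 on 2-bromo-6-fluorobenzaldehyde (K2CO3, DMF, 100 °C; fluoride ortho to the formyl group is displaced ahead of bromide) gives 2-bromo-6-(2,4-dibromophenoxy)benzaldehyde F5.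
- Baeyer–Villiger oxidation (mCPBA, CH2Cl2) with aryl migration gives 2-bromo-6-(2,4-dibromophenoxy)phenyl formate F6.
- Methanolysis (K2CO3 cat., MeOH) rejoins the route at 10.

**Step 2.**
- What may go wrong: base-induced isomerisation of the epoxy ketone to the 1,2-dione, or its oligomerisation, may outrun attack by the hindered, weakly nucleophilic phenoxide. Dehydration of the aldol-type adduct may also stall.
- Fallback: it makes the vinyl C–O bond by metal catalysis instead of epoxide opening. It sets out from 1 and 3.
- Pyridine-mediated α-iodination of 1 (I2, pyridine, CH2Cl2) gives 2-iodocyclopent-2-en-1-one F7.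
- Ullmann-type vinyl C–O coupling of F7 with 3 (CuI, N,N-dimethylglycine, Cs2CO3, dioxane, 70 °C) follows. The vinyl iodide reacts ahead of the aryl bromides. The route is rejoined at 5.

**Further compounds**
F1 | step 4 | racemic 2-(2,4-dibromophenoxy)cyclopentan-1-one (one enantiomer drawn) | O=C1CCC[C@@H]1Oc1ccc(Br)cc1Br
F2 | step 4 | racemic tert-butyl{[5-(2,4-dibromophenoxy)cyclopent-1-en-1-yl]oxy}dimethylsilane (one enantiomer drawn) | CC(C)(C)[Si](C)(C)OC1=CCC[C@@H]1Oc1ccc(Br)cc1Br
F3 | step 4 | racemic tert-butyl{[6,6-dibromo-2-(2,4-dibromophenoxy)bicyclo[3.1.0]hexan-1-yl]oxy}dimethylsilane, cis-fused, aryloxy anti to the CBr2 bridge (one enantiomer drawn) | CC(C)(C)[Si](C)(C)O[C@@]12[C@@H](Oc3ccc(Br)cc3Br)CC[C@@H]1C2(Br)Br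
F4 | step 4 | racemic 2-bromo-6-(2,4-dibromophenoxy)cyclohex-2-en-1-one (one enantiomer drawn) | O=C1C(Br)=CCC[C@@H]1Oc1ccc(Br)cc1Br
F5 | step 3 | 2-bromo-6-(2,4-dibromophenoxy)benzaldehyde | O=Cc1c(Br)cccc1Oc1ccc(Br)cc1Br
F6 | step 3 | 2-bromo-6-(2,4-dibromophenoxy)phenyl formate | O=COc1c(Br)cccc1Oc1ccc(Br)cc1Br
F7 | step 2 | 2-iodocyclopent-2-en-1-one | O=C1CCC=C1I
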